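**Plan**

- Numbering (eudesmane): ring A is C1–C2–C3–C4–C5–C10, ring B is C5–C6–C7–C8–C9–C10, the acrylate is C11(=C13)–C12, C14 sits on C10 and C15 on C4; β is the C14 face.
- Retrosynthetic cuts, in order: C5–OOH with C4=C15 back to a C4=C5 alkene; the O3 and O8 acyl groups back to a C3 ketone and a C8 alcohol; ring B at C7–C8; then the arm at C7=C11, C5–C6 and C10–C9, which leaves a ring A dione.
- Enabling feature: O8 and the C12 carbonyl are 1,4-related across C7–C11. With the alkene moved to C7=C11 and a bromide on C13, C7 (enoate β carbon) and C8 (aldehyde carbon) are both acceptors, and metalation at C13 turns C7 into the donor that closes ring B.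
- Forward order: ring A is bought; the C10 quaternary centre and its C9–C8 aldehyde arm come first, then the C5 allyl arm (with enone transposition) and its extension to the bromomethyl enoate, then ring B, then the O8 acetate, C3 reduction and acylation, and the C5 hydroperoxide.
- Stereochemistry: C10 from the ligand-controlled palladium allylation; C7 and C8 from the chair transition state of the ring closure, relayed from C10; C3 from axial hydride delivery; C5 from singlet oxygen attack anti to C14.

Key step: step 9

Remark: the (R)-ligand in step 4 is chosen by analogy with 2-methylcyclohexanone-derived substrates, where the (S)-ligand gives the (S)-2-allyl ketone; if the vinylogous ester responded in the opposite sense, the enantiomeric ligand would be used.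

**Route**

Step 1
Reactants: 1 2-methylcyclohexane-1,3-dione
Product: 2 3-isobutoxy-2-methylcyclohex-2-en-1-one
Conditions: i-BuOH, TsOH·H2O (cat.), toluene, reflux, Dean–Stark
Reagents that add atoms: 2-methylpropan-1-ol, CC(C)CO
Why: Acid-catalysed condensation of the symmetrical 1,3-dione with the alcohol under azeotropic removal of water (vinylogous esterification) gives the enol ether, which differentiates the two carbonyl groups for the later transposition.

Step 2
Reactants: 2 3-isobutoxy-2-methylcyclohex-2-en-1-one; 3 allyl chloroformate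
Product: 5 allyl 4-isobutoxy-3-methyl-2-oxocyclohex-3-ene-1-carboxylate, via lithium enolate 4 (not isolated)
Conditions: LiN(iPr)2 (2 equiv), THF, −78 °C; then 3, −78 → 0 °C
Reagents that add atoms: none
Why: Kinetic deprotonation of a vinylogous ester takes place at the α' methylene, and the lithium enolate 4 is C-acylated by the chloroformate (Claisen-type acylation) to the β-keto ester.

Step 3
Reactants: 5 allyl 4-isobutoxy-3-methyl-2-oxocyclohex-3-ene-1-carboxylate
Product: 6 allyl 4-isobutoxy-1,3-dimethyl-2-oxocyclohex-3-ene-1-carboxylate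
Conditions: MeI, Cs2CO3, MeCN, 50 °C
Reagents that add atoms: iodomethane, CI
Why: The doubly activated carbon of the β-keto ester is C-methylated under mild carbonate conditions (enolate alkylation), which creates a racemic quaternary centre that is ionised and reset in step 4.

Step 4
Reactants: 6 allyl 4-isobutoxy-1,3-dimethyl-2-oxocyclohex-3-ene-1-carboxylate
Product: 7 (6R)-6-allyl-3-isobutoxy-2,6-dimethylcyclohex-2-en-1-one
Conditions: Pd2(dba)3 (2.5 mol %), (R)-t-BuPHOX [(R)-4-tert-butyl-2-(2-diphenylphosphinophenyl)-4,5-dihydrooxazole] (6 mol %), toluene, 30 °C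
Reagents that add atoms: none
Why: Zerovalent palladium ionises the allyl ester, CO2 is lost, and the resulting prochiral enolate recombines with the π-allyl fragment inside the chiral phosphinooxazoline pocket (decarboxylative asymmetric allylic alkylation of Tsuji–Trost type), so that both enantiomers of 6 converge on the R quaternary centre, the future C10.

Step 5
Reactants: 7 (6R)-6-allyl-3-isobutoxy-2,6-dimethylcyclohex-2-en-1-one
Product: 9 2-[(1R)-4-isobutoxy-1,3-dimethyl-2-oxocyclohex-3-en-1-yl]acetaldehyde, via diol 8 (not isolated)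
Conditions: OsO4 (2 mol %), NaIO4, 2,6-lutidine, dioxane/H2O (3:1), 25 °C
Reagents that add atoms: osmium tetroxide, O=[Os](=O)(=O)=O (oxygen donor, turned over by NaIO4); sodium periodate, [Na+].[O-]I(=O)(=O)=O
Why: OsO4 dihydroxylates only the terminal monosubstituted alkene, the tetrasubstituted push-pull alkene of the vinylogous ester being inert, and NaIO4 cleaves diol 8 in the same flask (Lemieux–Johnson oxidation) to the C9–C8 aldehyde arm.

Step 6
Reactants: 9 2-[(1R)-4-isobutoxy-1,3-dimethyl-2-oxocyclohex-3-en-1-yl]acetaldehyde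
Product: 10 (6R)-6-(1,3-dioxolan-2-ylmethyl)-3-isobutoxy-2,6-dimethylcyclohex-2-en-1-one
Conditions: Me3SiOCH2CH2OSiMe3, Me3SiOTf (cat.), CH2Cl2, −78 °C
Reagents that add atoms: 1,2-bis(trimethylsilyloxy)ethane, C[Si](C)(C)OCCO[Si](C)(C)C
Why: Silyl triflate-catalysed acetalisation with the bis-silyl ether of ethylene glycol (Noyori acetalisation) protects the aldehyde at low temperature without protic acid, so the far less electrophilic vinylogous ester carbonyl and its enol ether stay untouched.

Step 7
Reactants: 10 (6R)-6-(1,3-dioxolan-2-ylmethyl)-3-isobutoxy-2,6-dimethylcyclohex-2-en-1-one; 11 allylmagnesium bromide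
Product: 14 2-[(1R)-2-allyl-1,3-dimethyl-4-oxocyclohex-2-en-1-yl]acetaldehyde, via magnesium alkoxide 12 (not isolated), via enone dioxolane 13 (not isolated)
Conditions: CH2=CHCH2MgBr, THF, −78 → 0 °C; then 2 M HCl, THF, 25 °C
Reagents that add atoms: water, O
Why: The allyl Grignard reagent adds 1,2 to the vinylogous ester carbonyl and aqueous acid then hydrolyses the enol ether, dehydrates the β-hydroxy ketone to the transposed enone (Stork–Danheiser sequence) and cleaves the dioxolane, which places the allyl group on C5 without touching the quaternary centre.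

Step 8
Reactants: 14 2-[(1R)-2-allyl-1,3-dimethyl-4-oxocyclohex-2-en-1-yl]acetaldehyde; 15 methyl 2-(bromomethyl)acrylate
Product: 16 methyl (2Z)-2-(bromomethyl)-4-[(6R)-2,6-dimethyl-3-oxo-6-(2-oxoethyl)cyclohex-1-en-1-yl]but-2-enoate
Conditions: 15 (5 equiv), second-generation Hoveyda–Grubbs catalyst RuCl2(H2IMes)(=CH–C6H4-2-OiPr) (10 mol %), 2,6-dichloro-1,4-benzoquinone (20 mol %), CH2Cl2, 40 °C
Reagents that add atoms: none
Why: Ruthenium-carbene cross-metathesis of the terminal alkene with an excess of the 2-substituted acrylate releases ethylene and gives the trisubstituted enoate with C6 anti to the ester (Z because CH2Br outranks the ester), as known for methacrylates and α-methylene lactones, while the quinone additive suppresses migration of the skipped alkene.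

Step 9
Reactants: 16 methyl (2Z)-2-(bromomethyl)-4-[(6R)-2,6-dimethyl-3-oxo-6-(2-oxoethyl)cyclohex-1-en-1-yl]but-2-enoate
Product: 20 methyl 8β-hydroxy-3-oxoeudesma-4,11(13)-dien-12-oate, via allylchromium dichloride 17 (not isolated), via chromium alkoxide 18 (not isolated), via trimethylsilyl ether 19 (not isolated)
Conditions: CrCl2 (20 mol %), Mn powder, Me3SiCl, THF, 25 °C, slow addition of 16 (high dilution); then 10% aq. citric acid, 0 °C
Reagents that add atoms: none
Why: Two single-electron transfers from divalent chromium convert the C13–Br bond into the trivalent allylchromium 17, whose γ carbon C7, now a donor, attacks the chromium-bound C8 aldehyde in an SE2' sense and regenerates the C11=C13 methylene, while Mn returns chromium to the divalent state and Me3SiCl caps alkoxide 18 as silyl ether 19 so that the cis alkoxide cannot lactonise onto C12. The closest known reaction type is the intramolecular Nozaki–Hiyama–Kishi (or zinc Barbier) allylation of aldehydes by 2-(bromomethyl)alk-2-enoates, run here in its manganese/chlorosilane turnover form. Ring B closes 6-exo-trig at the aldehyde carbonyl. C7 and C8 are set in a six-membered chromium chair of the Zimmerman–Traxler type in which the favoured Z-allylchromium (C6 anti to the ester) holds C6 axial and the aldehyde chain C9 equatorial, so that this chair is cis-fused to the forming ring B chair with C11 equatorial on C7 and oxygen axial on C8, that is cis C7/C8. Because the planar C4=C5 unit allows ring B only the chair in which C14 is axial, the axial C8 oxygen must lie on the C14 face, which relays the single existing centre C10 to 7β,8β. The step needs the aldehyde to react in preference to the enone and the ester and ring closure to outrun dimerisation, which the low reactivity of allylchromium toward ketones and esters and slow addition at high dilution secure.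

Step 10
Reactants: 20 methyl 8β-hydroxy-3-oxoeudesma-4,11(13)-dien-12-oate
Product: 21 methyl 8β-acetoxy-3-oxoeudesma-4,11(13)-dien-12-oate
Conditions: Ac2O, DMAP (cat.), pyridine, CH2Cl2, 0 °C, on the crude alcohol
Reagents that add atoms: acetic anhydride, CC(=O)OC(C)=O
Why: DMAP-catalysed acetylation (nucleophilic acyl transfer) esterifies the axial C8 hydroxyl directly after its release, which also removes the free hydroxyl before it can lactonise onto the C12 ester.

Step 11
Reactants: 21 methyl 8β-acetoxy-3-oxoeudesma-4,11(13)-dien-12-oate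
Product: 22 methyl 8β-acetoxy-3β-hydroxyeudesma-4,11(13)-dien-12-oate
Conditions: NaBH4, CeCl3·7H2O, MeOH, −78 → −20 °C
Reagents that add atoms: none
Why: Luche reduction delivers hydride 1,2 to the enone carbonyl along the axial trajectory on the α face, anti to the axial C14 methyl, giving the equatorial 3β allylic alcohol, and at low temperature leaves the acrylate, the acetate and the methyl ester alone.

Step 12
Reactants: 22 methyl 8β-acetoxy-3β-hydroxyeudesma-4,11(13)-dien-12-oate
Product: 23 methyl 8β-acetoxy-3β-(isobutyryloxy)eudesma-4,11(13)-dien-12-oate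
Conditions: (i-PrCO)2O, DMAP (cat.), pyridine, CH2Cl2, 0 → 25 °C
Reagents that add atoms: isobutyric anhydride, CC(C)C(=O)OC(=O)C(C)C
Why: DMAP-catalysed acylation of the secondary allylic alcohol with the anhydride forms the C3 isobutyrate with retention, and capping the hydroxyl removes its directing effect on singlet oxygen, which would steer the oxygen to C4.

Step 13
Reactants: 23 methyl 8β-acetoxy-3β-(isobutyryloxy)eudesma-4,11(13)-dien-12-oate
Product: 24 methyl 8β-acetoxy-5α-hydroperoxy-3β-(isobutyryloxy)eudesma-4(15),11(13)-dien-12-oate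
Conditions: O2, visible light, 5,10,15,20-tetraphenylporphyrin (cat.), CH2Cl2, 0 °C
Reagents that add atoms: dioxygen, O=O
Why: Singlet oxygen reacts only with the electron-rich tetrasubstituted C4=C5 alkene (Schenck ene reaction), approaching C5 from the α face anti to the axial C14 methyl and taking a hydrogen from the C15 methyl, which gives the 5α-hydroperoxide and the C4=C15 methylene while the acrylate alkene is too electron-poor to react.

**Compound list**

1 | 2-methylcyclohexane-1,3-dione | CC1C(=O)CCCC1=O | starting material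
2 | 3-isobutoxy-2-methylcyclohex-2-en-1-one | CC1=C(OCC(C)C)CCCC1=O | intermediate
3 | allyl chloroformate | C=CCOC(=O)Cl | starting material
4 | lithium 5-isobutoxy-6-methylcyclohexa-1,5-dien-1-olate (α' enolate of 2, formed in the flask) | CC1=C(OCC(C)C)CCC=C1O[Li] | intermediate
5 | allyl 4-isobutoxy-3-methyl-2-oxocyclohex-3-ene-1-carboxylate (racemic) | C=CCOC(=O)C1CCC(OCC(C)C)=C(C)C1=O | intermediate
6 | allyl 4-isobutoxy-1,3-dimethyl-2-oxocyclohex-3-ene-1-carboxylate (racemic) | C=CCOC(=O)C1(C)CCC(OCC(C)C)=C(C)C1=O | intermediate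
7 | (6R)-6-allyl-3-isobutoxy-2,6-dimethylcyclohex-2-en-1-one | C=CC[C@@]1(C)CCC(OCC(C)C)=C(C)C1=O | intermediate
8 | (6R)-6-(2,3-dihydroxypropyl)-3-isobutoxy-2,6-dimethylcyclohex-2-en-1-one (both carbinol epimers, formed in the flask) | OCC(O)C[C@@]1(C)CCC(OCC(C)C)=C(C)C1=O | intermediate
9 | 2-[(1R)-4-isobutoxy-1,3-dimethyl-2-oxocyclohex-3-en-1-yl]acetaldehyde | O=CC[C@@]1(C)CCC(OCC(C)C)=C(C)C1=O | intermediate
10 | (6R)-6-(1,3-dioxolan-2-ylmethyl)-3-isobutoxy-2,6-dimethylcyclohex-2-en-1-one | C1COC(O1)C[C@@]2(C)CCC(OCC(C)C)=C(C)C2=O | intermediate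
11 | allylmagnesium bromide | C=CC[Mg]Br | starting material
12 | bromomagnesium (6R)-1-allyl-6-(1,3-dioxolan-2-ylmethyl)-3-isobutoxy-2,6-dimethylcyclohex-2-en-1-olate (both carbinol epimers, formed in the flask) | C1COC(O1)C[C@@]2(C)CCC(OCC(C)C)=C(C)C2(O[Mg]Br)CC=C | intermediate
13 | (4R)-3-allyl-4-(1,3-dioxolan-2-ylmethyl)-2,4-dimethylcyclohex-2-en-1-one (formed in the flask) | C1COC(O1)C[C@@]2(C)CCC(=O)C(C)=C2CC=C | intermediate
14 | 2-[(1R)-2-allyl-1,3-dimethyl-4-oxocyclohex-2-en-1-yl]acetaldehyde | O=CC[C@@]1(C)CCC(=O)C(C)=C1CC=C | intermediate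
15 | methyl 2-(bromomethyl)acrylate | C=C(CBr)C(=O)OC | starting material
16 | methyl (2Z)-2-(bromomethyl)-4-[(6R)-2,6-dimethyl-3-oxo-6-(2-oxoethyl)cyclohex-1-en-1-yl]but-2-enoate | O=CC[C@@]1(C)CCC(=O)C(C)=C1C/C=C(\CBr)C(=O)OC | intermediate
17 | allylchromium dichloride from 16 (C13–CrCl2, trivalent chromium, solvent ligands omitted, formed in the flask) | O=CC[C@@]1(C)CCC(=O)C(C)=C1C/C=C(\C[Cr](Cl)Cl)C(=O)OC | intermediate
18 | chromium alkoxide of 20 (O8–CrCl2, trivalent chromium, formed in the flask) | C=C(C(=O)OC)[C@H]1CC2=C(C)C(=O)CC[C@]2(C)C[C@H]1O[Cr](Cl)Cl | intermediate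
19 | methyl 3-oxo-8β-(trimethylsilyloxy)eudesma-4,11(13)-dien-12-oate (7αH, formed in the flask) | C=C(C(=O)OC)[C@H]1CC2=C(C)C(=O)CC[C@]2(C)C[C@H]1O[Si](C)(C)C | intermediate
20 | methyl 8β-hydroxy-3-oxoeudesma-4,11(13)-dien-12-oate (7αH, 10β-methyl) | C=C(C(=O)OC)[C@H]1CC2=C(C)C(=O)CC[C@]2(C)C[C@H]1O | intermediate
21 | methyl 8β-acetoxy-3-oxoeudesma-4,11(13)-dien-12-oate | C=C(C(=O)OC)[C@H]1CC2=C(C)C(=O)CC[C@]2(C)C[C@H]1OC(C)=O | intermediate
22 | methyl 8β-acetoxy-3β-hydroxyeudesma-4,11(13)-dien-12-oate | C=C(C(=O)OC)[C@H]1CC2=C(C)[C@@H](O)CC[C@]2(C)C[C@H]1OC(C)=O | intermediate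
23 | methyl 8β-acetoxy-3β-(isobutyryloxy)eudesma-4,11(13)-dien-12-oate | C=C(C(=O)OC)[C@H]1CC2=C(C)[C@@H](OC(=O)C(C)C)CC[C@]2(C)C[C@H]1OC(C)=O | intermediate
24 | methyl 8β-acetoxy-5α-hydroperoxy-3β-(isobutyryloxy)eudesma-4(15),11(13)-dien-12-oate (CNP0244758.1) | C=C(C(=O)OC)[C@H]1C[C@@]2(OO)C(=C)[C@@H](OC(=O)C(C)C)CC[C@]2(C)C[C@H]1OC(C)=O | target

**Step count and risks**

Total step count: 13. Longest linear sequence: 13 steps (1 to 24).

The three steps most likely to fail are steps 8, 9 and 13.

In step 8 the ruthenium carbene may stall on the hindered, electron-poor 2-substituted acrylate or be consumed by the allylic bromide. Compound 14 would then homodimerise, or its skipped terminal alkene would migrate into conjugation with the enone. The fallback sets out from 14 and makes the C–Br bond after the C7=C11 bond, so that no allylic halide meets the carbene. Cross-metathesis of 14 with methyl 2-(hydroxymethyl)acrylate under the conditions of step 8 should give methyl (2E)-2-(hydroxymethyl)-4-[(6R)-2,6-dimethyl-3-oxo-6-(2-oxoethyl)cyclohex-1-en-1-yl]but-2-enoate F1. Corey–Kim bromination of its primary allylic alcohol (N-bromosuccinimide, Me2S, CH2Cl2, −20 → 0 °C) leaves the aldehyde alone and comes back to the route at 16.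

In step 9 the allylchromium may equilibrate to the E form (C6 syn to the ester) before it adds. Ring B would then close through the chair with C6 equatorial and give the trans C7/C8 alcohol. The fallback sets out from 16: the same closure would then deliver methyl 8α-hydroxy-3-oxoeudesma-4,11(13)-dien-12-oate F2. Its equatorial C8 hydroxyl is inverted and acetylated in one operation by a Mitsunobu reaction (PPh3, diisopropyl azodicarboxylate, AcOH, toluene, 0 → 25 °C). This comes back to the route at 21 and makes step 10 unnecessary.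

In step 13 hydrogen abstraction may lack site selectivity: abstraction from C6 (oxygen ending on C4) or from C3 can compete with abstraction from C15. The fallback sets out from 23 and builds the C5–O bond by epoxide chemistry rather than by an ene reaction.

- Epoxidation with mCPBA (NaHCO3, CH2Cl2, 0 °C), anti to C14 and selective for the electron-rich alkene, should give methyl 8β-acetoxy-4α,5α-epoxy-3β-(isobutyryloxy)eudesm-11(13)-en-12-oate F3.
- Silyl triflate/amidine isomerisation of the epoxide (Me3SiOTf, DBU, toluene, 0 → 25 °C) with loss of a C15 proton should give methyl 8β-acetoxy-3β-(isobutyryloxy)-5α-(trimethylsilyloxy)eudesma-4(15),11(13)-dien-12-oate F4.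
- Mild desilylation (citric acid, MeOH, 0 °C) gives methyl 8β-acetoxy-5α-hydroxy-3β-(isobutyryloxy)eudesma-4(15),11(13)-dien-12-oate F5.
- Acid-catalysed exchange of the tertiary allylic hydroxyl with H2O2 (50% H2O2, H2SO4 cat., Et2O, 0 °C), with capture of the allyl cation at C5 anti to C14, comes back to the route at 24.

**Further compounds**

F1 | step 8 | methyl (2E)-2-(hydroxymethyl)-4-[(6R)-2,6-dimethyl-3-oxo-6-(2-oxoethyl)cyclohex-1-en-1-yl]but-2-enoate | O=CC[C@@]1(C)CCC(=O)C(C)=C1C/C=C(\CO)C(=O)OC
F2 | step 9 | methyl 8α-hydroxy-3-oxoeudesma-4,11(13)-dien-12-oate | C=C(C(=O)OC)[C@H]1CC2=C(C)C(=O)CC[C@]2(C)C[C@@H]1O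
F3 | step 13 | methyl 8β-acetoxy-4α,5α-epoxy-3β-(isobutyryloxy)eudesm-11(13)-en-12-oate | C=C(C(=O)OC)[C@H]1C[C@]23O[C@]3(C)[C@@H](OC(=O)C(C)C)CC[C@]2(C)C[C@H]1OC(C)=O
F4 | step 13 | methyl 8β-acetoxy-3β-(isobutyryloxy)-5α-(trimethylsilyloxy)eudesma-4(15),11(13)-dien-12-oate | C=C(C(=O)OC)[C@H]1C[C@@]2(O[Si](C)(C)C)C(=C)[C@@H](OC(=O)C(C)C)CC[C@]2(C)C[C@H]1OC(C)=O
F5 | step 13 | methyl 8β-acetoxy-5α-hydroxy-3β-(isobutyryloxy)eudesma-4(15),11(13)-dien-12-oate | C=C(C(=O)OC)[C@H]1C[C@@]2(O)C(=C)[C@@H](OC(=O)C(C)C)CC[C@]2(C)C[C@H]1OC(C)=O
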